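**Retrosynthetic overview** (ring A = trioxygenated ring bearing the carbinol, B = para-phenylene, C = 1,2,3-trisubstituted ring with one OH, D = meta-phenylene)
1. 15 ⇐ 14: one hydrogenolysis removes the benzyl ether (ring C) and the diphenylmethylene ketal (ring A).
2. 14 ⇐ 13: the 18-membered ring is closed last, at the ring A–O–ring B diaryl ether C–O bond (aryl bromide + phenol).
3. 13 ⇐ 12: the S carbinol comes from asymmetric transfer hydrogenation of the aryl benzyl ketone; 12 ⇐ 10 + 2 (acylation of an arylacetic acid dianion, loss of CO2).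
4. 10 ⇐ 7 + 8 (hydroboration and B-alkyl Suzuki coupling give the ring B–CH2CH2–ring C bridge); 7 ⇐ 6 (methylenation).
5. 6 ⇐ 4 + 5: the ring C–O–ring D diaryl ether C–O bond by SNAr. Ring order: dioxole ketal on ring A (step 1), then the macrocycle (step 8); the four benzene rings are bought.

Assumption: the carbinol carbon of the target is S (read from the SMILES), and 1 and 3 are taken as catalogue starting materials.

**Step 1**
Reactants: 1 methyl 3-bromo-4,5-dihydroxybenzoate
Product: 2 methyl 7-bromo-2,2-diphenyl-1,3-benzodioxole-5-carboxylate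
Conditions: Ph2CCl2 (1.3 equiv), K2CO3, MeCN, 60 °C
Reagents that add atoms: dichlorodiphenylmethane, ClC(Cl)(c1ccccc1)c1ccccc1
Why: Double Williamson-type substitution (catechol ketalisation): the two adjacent phenoxides displace both chlorides of the gem-dichloride and close the five-membered dioxole, which masks both ring A hydroxyls with a group that later falls off by hydrogenolysis and places no flexible benzyl ether next to the C–Br bond.

**Step 2**
Reactants: 3 2-fluoro-3-hydroxybenzaldehyde
Product: 4 3-(benzyloxy)-2-fluorobenzaldehyde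
Conditions: BnBr, K2CO3, DMF, rt
Reagents that add atoms: benzyl bromide, BrCc1ccccc1
Why: Williamson ether synthesis: the phenoxide is alkylated by benzyl bromide, and an ether (not a phenoxide) next to fluorine keeps the ring electrophilic for the next step.

**Step 3**
Reactants: 4 3-(benzyloxy)-2-fluorobenzaldehyde, 5 3-hydroxyphenylacetic acid
Product: 6 2-{3-[2-(benzyloxy)-6-formylphenoxy]phenyl}acetic acid
Conditions: K2CO3 (3 equiv), DMSO, 110 °C; then aq. HCl
Reagents that add atoms: none
Why: SNAr (addition–elimination): the fluoride ortho to the formyl group is displaced by the phenoxide of 5 through a formyl-stabilised Meisenheimer adduct; the carboxylate is a much poorer nucleophile, and as a carboxylate the arylacetic CH2 is too weakly acidic to condense with the aldehyde.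

**Step 4**
Reactants: 6 2-{3-[2-(benzyloxy)-6-formylphenoxy]phenyl}acetic acid
Product: 7 2-{3-[2-(benzyloxy)-6-ethenylphenoxy]phenyl}acetic acid
Conditions: Ph3PCH3Br (1.5 equiv), KOtBu (2.5 equiv), THF, 0 °C to rt; then aq. HCl
Reagents that add atoms: methyltriphenylphosphonium bromide, C[P+](c1ccccc1)(c1ccccc1)c1ccccc1.[Br-]
Why: Wittig methylenation: the non-stabilised ylide converts only the aldehyde into the vinyl group, one extra equivalent of base holding the acid as its inert carboxylate.

**Step 5**
Reactants: 7 2-{3-[2-(benzyloxy)-6-ethenylphenoxy]phenyl}acetic acid, 8 4-iodophenol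
Product: 10 2-{3-[2-(benzyloxy)-6-[2-(4-hydroxyphenyl)ethyl]phenoxy]phenyl}acetic acid, via B-alkyl-9-BBN adduct 9 (not isolated)
Conditions: 9-BBN (2.2 equiv), THF, 0 °C to rt; then 8, Pd(dppf)Cl2 (5 mol %), aq. K3PO4, DMF, 50 °C; then aq. HCl
Reagents that add atoms: none
Why: Hydroboration then Suzuki–Miyaura B-alkyl coupling: 9-BBN adds anti-Markovnikov to the styrene (the acid only consumes one hydride, giving an acyloxyborane that is hydrolysed later) and the primary alkylborane couples with the aryl iodide of unprotected 8 under aqueous base, giving the saturated two-carbon bridge directly.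

**Step 6**
Reactants: 10 2-{3-[2-(benzyloxy)-6-[2-(4-hydroxyphenyl)ethyl]phenoxy]phenyl}acetic acid, 2 methyl 7-bromo-2,2-diphenyl-1,3-benzodioxole-5-carboxylate
Product: 12 2-{3-[2-(benzyloxy)-6-[2-(4-hydroxyphenyl)ethyl]phenoxy]phenyl}-1-(7-bromo-2,2-diphenyl-1,3-benzodioxol-5-yl)ethan-1-one, via beta-keto acid 11 (not isolated)
Conditions: 10, tBuMgCl (3.1 equiv), THF, 55 °C; then 2 and tBuMgCl (1.1 equiv) added together, 60 °C; then aq. HCl, 40 °C
Reagents that add atoms: none
Why: Ivanov-type Claisen acylation: the magnesium enediolate of the arylacetic acid (the phenol riding as its magnesium salt) attacks the methyl ester of 2, and the beta-keto acid set free on acidification loses CO2 to give the aryl benzyl ketone; tBuMgCl is too hindered to add to the ester or to exchange with the aryl bromide.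

**Step 7**
Reactants: 12 2-{3-[2-(benzyloxy)-6-[2-(4-hydroxyphenyl)ethyl]phenoxy]phenyl}-1-(7-bromo-2,2-diphenyl-1,3-benzodioxol-5-yl)ethan-1-one
Product: 13 (1S)-2-{3-[2-(benzyloxy)-6-[2-(4-hydroxyphenyl)ethyl]phenoxy]phenyl}-1-(7-bromo-2,2-diphenyl-1,3-benzodioxol-5-yl)ethan-1-ol
Conditions: RuCl[(S,S)-TsDPEN](p-cymene) (2 mol %), HCO2H/Et3N 5:2, DMF, 40 °C
Reagents that add atoms: none
Why: Noyori asymmetric transfer hydrogenation: the (S,S)-TsDPEN ruthenium hydride recognises the aryl ketone (no ortho substituent on ring A) through a CH–π contact and delivers hydride to the face that gives the S alcohol, the same sense as acetophenone to (S)-1-phenylethanol since aryl outranks CH2Ar; aryl bromide, ketal, benzyl ether and phenol are untouched.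

**Step 8**
Reactants: 13 (1S)-2-{3-[2-(benzyloxy)-6-[2-(4-hydroxyphenyl)ethyl]phenoxy]phenyl}-1-(7-bromo-2,2-diphenyl-1,3-benzodioxol-5-yl)ethan-1-ol
Product: 14 protected S macrocycle (target skeleton with the ring A catechol oxygens bridged by CPh2 as a 2,2-diphenyl-1,3-dioxole, the ring C oxygen as benzyl ether, free S secondary alcohol)
Conditions: Pd2(dba)3 (5 mol %), Me4tBuXPhos (12 mol %), K3PO4, toluene, 100 °C, 13 added over 10 h to 2 mM
Reagents that add atoms: none
Why: Proposed new method: palladium-catalysed macrocyclising diaryl ether formation (intramolecular O-arylation closing an 18-membered ring), a ring closure so far done with copper (Ullmann) or by SNAr; zerovalent palladium carrying the bulky di-tert-butylbiarylphosphine adds oxidatively to the C–Br bond of ring A, the tethered ring B phenoxide (formed by K3PO4) replaces bromide on divalent palladium to give a 19-membered aryl(aryloxo)palladium chelate, and the bulky ligand forces C–O reductive elimination; since each long-lived aryl–palladium species carries its own phenoxide, ring closure should outrun oligomerisation at 2 mM, the secondary alcohol is not deprotonated by phosphate and cannot reach the metal on its own ring, and no flexible ortho-benzyl ether is present for competing C–H arylation; closest known reaction types are the intermolecular palladium/biarylphosphine diaryl ether coupling, palladium C–N macrocyclisation and the copper Ullmann macro-etherification; the stereocentre is not touched.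

**Step 9**
Reactants: 14 protected S macrocycle
Product: 15 target CNP0333307.1 (S alcohol, three free phenols)
Conditions: H2 (1 atm), 10 % Pd/C, THF/MeOH, rt
Reagents that add atoms: none
Why: Hydrogenolysis: palladium on carbon cleaves the benzylic C–O bonds of the benzyl ether (to toluene) and of the diphenylmethylene ketal (to diphenylmethane) under neutral conditions, in which the secondary benzylic alcohol is a poor leaving group and keeps its S configuration.

**Compound list**
1 | methyl 3-bromo-4,5-dihydroxybenzoate | COC(=O)c1cc(O)c(O)c(Br)c1 | starting material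
2 | methyl 7-bromo-2,2-diphenyl-1,3-benzodioxole-5-carboxylate | COC(=O)c1cc(Br)c2OC(c3ccccc3)(c3ccccc3)Oc2c1 | intermediate
3 | 2-fluoro-3-hydroxybenzaldehyde | O=Cc1cccc(O)c1F | starting material
4 | 3-(benzyloxy)-2-fluorobenzaldehyde | O=Cc1cccc(OCc2ccccc2)c1F | intermediate
5 | 3-hydroxyphenylacetic acid | OC(=O)Cc1cccc(O)c1 | starting material
6 | 2-{3-[2-(benzyloxy)-6-formylphenoxy]phenyl}acetic acid | OC(=O)Cc1cccc(Oc2c(C=O)cccc2OCc2ccccc2)c1 | intermediate
7 | 2-{3-[2-(benzyloxy)-6-ethenylphenoxy]phenyl}acetic acid | OC(=O)Cc1cccc(Oc2c(C=C)cccc2OCc2ccccc2)c1 | intermediate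
8 | 4-iodophenol | Oc1ccc(I)cc1 | starting material
9 | B-alkyl-9-BBN adduct of 7 (ArCH2CH2–B of 9-borabicyclo[3.3.1]nonane, carboxyl group as its 9-BBN acyloxyborane) | O=C(OB1C2CCCC1CCC2)Cc1cccc(Oc2c(CCB3C4CCCC3CCC4)cccc2OCc2ccccc2)c1 | intermediate
10 | 2-{3-[2-(benzyloxy)-6-[2-(4-hydroxyphenyl)ethyl]phenoxy]phenyl}acetic acid | OC(=O)Cc1cccc(Oc2c(CCc3ccc(O)cc3)cccc2OCc2ccccc2)c1 | intermediate
11 | 3-(7-bromo-2,2-diphenyl-1,3-benzodioxol-5-yl)-2-{3-[2-(benzyloxy)-6-[2-(4-hydroxyphenyl)ethyl]phenoxy]phenyl}-3-oxopropanoic acid (racemic at C-2) | OC(=O)C(C(=O)c1cc(Br)c2OC(c3ccccc3)(c3ccccc3)Oc2c1)c1cccc(Oc2c(CCc3ccc(O)cc3)cccc2OCc2ccccc2)c1 | intermediate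
12 | 2-{3-[2-(benzyloxy)-6-[2-(4-hydroxyphenyl)ethyl]phenoxy]phenyl}-1-(7-bromo-2,2-diphenyl-1,3-benzodioxol-5-yl)ethan-1-one | O=C(Cc1cccc(Oc2c(CCc3ccc(O)cc3)cccc2OCc2ccccc2)c1)c1cc(Br)c2OC(c3ccccc3)(c3ccccc3)Oc2c1 | intermediate
13 | (1S)-2-{3-[2-(benzyloxy)-6-[2-(4-hydroxyphenyl)ethyl]phenoxy]phenyl}-1-(7-bromo-2,2-diphenyl-1,3-benzodioxol-5-yl)ethan-1-ol | O[C@@H](Cc1cccc(Oc2c(CCc3ccc(O)cc3)cccc2OCc2ccccc2)c1)c1cc(Br)c2OC(c3ccccc3)(c3ccccc3)Oc2c1 | intermediate
14 | protected S macrocycle (ring A catechol as diphenylmethylene ketal, ring C phenol as benzyl ether, free S alcohol) | C4(c5ccccc5)(c5ccccc5)Oc1cc2cc(c1O4)Oc1ccc(cc1)CCc1cccc(OCc6ccccc6)c1Oc1cccc(c1)C[C@@H]2O | intermediate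
15 | CNP0333307.1, S-configured macrocyclic bis(bibenzyl) triphenol carbinol | Oc1cc2cc(c1O)Oc1ccc(cc1)CCc1cccc(O)c1Oc1cccc(c1)C[C@@H]2O | target

**Totals**
Total step count: 9. Longest linear sequence: 8 steps (3 → 4 → 6 → 7 → 10 → 12 → 13 → 14 → 15); step 1 is a one-step side branch.

**Three steps most likely to fail**

Step 8 (the proposed palladium ring closure). Reductive elimination from an electron-rich aryl–palladium phenoxide may be slow, leading to protodebromination or oligomers. The fallback uses known chemistry and sets out from 13: palladium-catalysed borylation of the aryl bromide with tetrahydroxydiboron (Pd(OAc)2, XPhos, KOAc, EtOH, 80 °C) gives the arylboronic acid F1. F1 is closed by an oxidative copper-mediated Chan–Lam–Evans phenol arylation (Cu(OAc)2, pyridine, 4 Å sieves, CH2Cl2, air, rt, 2 mM). This comes back to the route at 14.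

Step 6 (dianion acylation). The magnesium tri-anion of 10 may be poorly soluble, or tBuMgCl may attack ester 2 before the enediolate does. The fallback sets out from 10 and drops the one-pot dianion method for a stepwise ester-enolate sequence. Fischer esterification (MeOH, cat. H2SO4) gives the methyl ester F2. Crossed Claisen condensation of its lithium enolate with 2 (LiHMDS 3.2 equiv, THF, −78 to 0 °C, the phenol as its lithium salt) gives the beta-keto ester F3. Krapcho dealkoxycarbonylation (LiCl, wet DMSO, 130 °C) comes back to the route at 12.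

Step 5 (hydroboration and B-alkyl Suzuki coupling). The free carboxylic acid may interfere with 9-BBN, and the unprotected iodophenol may couple sluggishly. The fallback sets out from 6 and replaces steps 4 and 5 by olefination and reduction. Wittig reaction with (4-hydroxybenzyl)triphenylphosphonium bromide (LiHMDS 3.3 equiv, THF) gives the stilbene acid F4 as an E/Z mixture. Diimide reduction (TsNHNH2, NaOAc, THF/H2O, reflux) saturates the alkene without touching the benzyl ether and comes back to the route at 10.

**Further compounds**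
F1 | step 8 | boronic acid analogue of 13: [6-{(1S)-1-hydroxy-2-(3-{2-(benzyloxy)-6-[2-(4-hydroxyphenyl)ethyl]phenoxy}phenyl)ethyl}-2,2-diphenyl-1,3-benzodioxol-4-yl]boronic acid | O[C@@H](Cc1cccc(Oc2c(CCc3ccc(O)cc3)cccc2OCc2ccccc2)c1)c1cc(B(O)O)c2OC(c3ccccc3)(c3ccccc3)Oc2c1
F2 | step 6 | methyl 2-{3-[2-(benzyloxy)-6-[2-(4-hydroxyphenyl)ethyl]phenoxy]phenyl}acetate | COC(=O)Cc1cccc(Oc2c(CCc3ccc(O)cc3)cccc2OCc2ccccc2)c1
F3 | step 6 | methyl 3-(7-bromo-2,2-diphenyl-1,3-benzodioxol-5-yl)-2-{3-[2-(benzyloxy)-6-[2-(4-hydroxyphenyl)ethyl]phenoxy]phenyl}-3-oxopropanoate (racemic) | COC(=O)C(C(=O)c1cc(Br)c2OC(c3ccccc3)(c3ccccc3)Oc2c1)c1cccc(Oc2c(CCc3ccc(O)cc3)cccc2OCc2ccccc2)c1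
F4 | step 5 | 2-{3-[2-(benzyloxy)-6-[2-(4-hydroxyphenyl)ethenyl]phenoxy]phenyl}acetic acid (E/Z mixture) | OC(=O)Cc1cccc(Oc2c(C=Cc3ccc(O)cc3)cccc2OCc2ccccc2)c1
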